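The numbers in the tables are simulated with constants of no real substance; the scatter is artificial.

Two questions were put to me about alder, oak and larch: how much D stands at the end, and which way that amount moves as the charge of Z goes up.

| setting | north-west | alder | oak | larch |
|---|---|---|---|---|
| G | 1 M | 1.0 M | 1.0 M | 1.0 M |
| L | 1 M | 0.700 M | 0.700 M | 0.700 M |
| Z | 0.050 M | 0.0500 M | 0.0800 M | 0.120 M |
| remark | run made earlier |  |  |  |
| time |  | 40 h | 40 h | 40 h |

north-west run (percent of the G charged)

| time / h | D / % |
|---|---|
| 1.00 | 16.8 |
| 2.50 | 32.7 |
| 5.00 | 47.4 |
| 8.00 | 57.0 |
| 10.0 | 61.3 |
| 15.0 | 68.6 |

(scatter of a reading: 0.3 percentage points)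

- amount of D at the end, in percent of the G charged for alder, oak, larch, in this order
- how that number moves from the first to the last of them (rises, then falls / rises all the way / hardly changes / falls, then rises / falls all the way)

- "hardly changes" means that all values lie within two and a half points (for a concentration: within two and a half percent of the largest)
- no earlier run changes the charge of Z; that part of a forecast is a guess

**Main step.** I began with G and L giving D, one of each. L is then the limiting reagent, and D can't pass 70.0% in alder, oak or larch. This is my ceiling, the charge c(L) over the charge c(G).

**Added slowing.** In the north-west run, where G and L were charged equal, the rate of D fell by a factor of 11.5 from the first reading to the last two, while what remained fell by a factor of 2.61. The ratio of their logarithms gives a total order of about 2.54, as a reading. That slowing could leave D short of the ceiling at 40 h, but one run doesn't split the order between G and L, so I put no figure on it.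

**Adding Z.** No run varied Z, so this part was my guess. If each Z consumed one L, the ceiling would drop by c(Z)/c(G), to 65.0% in alder, 62.0% in oak and 58.0% in larch. I therefore expected a fall.

**The forecast.** The forecast gave 58%, 63% and 66%, so rises all the way, holding that “Z is probably a catalyst or promoter”. On the direction, my reckoning differed from it.

**The flasks.** They gave 65.0%, 62.0% and 58.0%, so falls all the way.

    L + Z → E (k = 5.00 M⁻¹ h⁻¹)
    G + L → D, rate k2*[G]^2*[L]^0.5 (k = 0.220 M⁻¹·⁵ h⁻¹)

**Where L went.** At 40.0 h, alder held L at 0% and Z at 0% of their charges, with E at 0.0500 M, and D stood 5 percentage points under the ceiling, matching its c(Z)/c(G) of 5.00%. Larch stood 12 points under the ceiling, matching its own 12.0%. The conversion of L and Z into E is a part of the reason for the fall from alder to larch, at most the largest single effect: D moved by −7 points from alder to larch with that step in place and by 0 points with it switched off, when larch stood at the ceiling, 70.0%.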